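**Plan**
- Retrosynthetic cuts: first the acetate used to fix the hemiacetal carbon, then the fumarate ester C–O bond, then three C–C bonds of ring A in one (2+2+2) cut, and last the aryl ester and alkynyl ether C–O bonds to the ring B catechol. The three ring A bonds run from the ether-bearing to the carbonyl-bearing carbon, from the methyl-bearing carbon to CH, and from the hydroxy-bearing to the formyl-bearing carbon.
- Enabling feature: ring A (methyl, hydroxy, formyl arene) is fused to the seven-membered lactone ring C through its ether-bearing carbon and its ester-carbonyl-bearing carbon. These two carbons hang, through O and through O–C(=O), on the two adjacent oxygens of ring B, so a catechol carrying an ynol ether and a but-2-ynoate holds two alkynes side by side and can become rings A and C at once.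
- Forward: ring B is made as a hexasubstituted benzene from a methoxycatechol by three metalations. The catechol oxygens are told apart by the ortho formyl group, and the ynol ether and then the ynoate are attached. Rhodium closes ring C and ring A together with an alkoxyacetylene. Debenzylation, fumaroylation and BCl3 deprotection then close the lactol ring last.
- Stereochemistry: the single stereocentre, the (R) hemiacetal carbon, is set by lipase-catalysed dynamic kinetic acetylation of the equilibrating lactol and kept in a lipase deacetylation that breaks only the acyl C–O bond.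

Key step: step 13

Assumption: the hemiacetal carbon of the 3-hydroxyphthalide holds its configuration in the solid and in neutral aprotic solution near 0 °C, and equilibrates through the ring-opened formyl acid only in warm, protic or basic media.

Step 1
Reactants: 1 4-methoxycatechol (4-methoxybenzene-1,2-diol)
Product: 2 4-methoxy-1,2-bis(methoxymethoxy)benzene
Conditions: MOMCl, i-Pr2NEt, CH2Cl2, 0 °C → rt
Reagents that add atoms: chloromethyl methyl ether, COCCl
Why: Williamson-type O-alkylation of both phenols gives acetal ethers that direct ortho-metalation and can later be removed with acid while methyl and benzyl ethers stay in place.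

Step 2
Reactants: 2 4-methoxy-1,2-bis(methoxymethoxy)benzene
Product: 4 2-[(benzyloxy)methyl]-1-methoxy-3,4-bis(methoxymethoxy)benzene, via aryllithium 3 (not isolated)
Conditions: n-BuLi, THF, 0 °C; then BnOCH2Cl, −78 °C → rt
Reagents that add atoms: benzyl chloromethyl ether, ClCOCc1ccccc1
Why: Directed ortho-metalation should remove the proton flanked by the methoxy and a methoxymethoxy group, the doubly coordinated and most acidic site, and alkylation of the aryllithium by the chloromethyl ether installs the benzyl-protected hydroxymethyl carbon in the same operation.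

Step 3
Reactants: 4 2-[(benzyloxy)methyl]-1-methoxy-3,4-bis(methoxymethoxy)benzene
Product: 5 3-[(benzyloxy)methyl]-1-bromo-2-methoxy-4,5-bis(methoxymethoxy)benzene
Conditions: NBS, MeCN, 0 °C
Reagents that add atoms: N-bromosuccinimide, O=C1CCC(=O)N1Br
Why: Electrophilic aromatic bromination should go to the free position that is ortho to the methoxy group and para to a methoxymethoxy group, since the other free position is activated by one oxygen only.

Step 4
Reactants: 5 3-[(benzyloxy)methyl]-1-bromo-2-methoxy-4,5-bis(methoxymethoxy)benzene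
Product: 7 methyl 3-[(benzyloxy)methyl]-2-methoxy-4,5-bis(methoxymethoxy)benzoate, via aryllithium 6 (not isolated)
Conditions: n-BuLi, THF, −78 °C; then ClCO2Me (excess), −78 °C → rt
Reagents that add atoms: methyl chloroformate, COC(=O)Cl
Why: Bromine–lithium exchange outruns any deprotonation at −78 °C, and acylation of the aryllithium by excess chloroformate gives the methyl benzoate.

Step 5
Reactants: 7 methyl 3-[(benzyloxy)methyl]-2-methoxy-4,5-bis(methoxymethoxy)benzoate
Product: 9 methyl 3-[(benzyloxy)methyl]-6-formyl-2-methoxy-4,5-bis(methoxymethoxy)benzoate, via arylmagnesium chloride 8 (not isolated)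
Conditions: TMPMgCl·LiCl, THF, 0 °C → rt; then DMF; aq NH4Cl
Reagents that add atoms: N,N-dimethylformamide, CN(C)C=O
Why: Directed ortho-magnesiation with the Knochel–Hauser base should take the last ring proton, which lies between the ester and a methoxymethoxy group, without attacking the methyl ester, and DMF then formylates the arylmagnesium (Bouveault-type formylation).

Step 6
Reactants: 9 methyl 3-[(benzyloxy)methyl]-6-formyl-2-methoxy-4,5-bis(methoxymethoxy)benzoate
Product: 10 methyl 3-[(benzyloxy)methyl]-6-formyl-4,5-dihydroxy-2-methoxybenzoate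
Conditions: TFA, CH2Cl2, 0 °C → rt; then H2O
Reagents that add atoms: none
Why: Acid-catalysed cleavage of the two aryl methoxymethyl acetals frees the catechol, while the benzyl ether, methyl ether, ester and aldehyde are inert and the fully substituted ring cannot be alkylated by the released formaldehyde equivalents.

Step 7
Reactants: 10 methyl 3-[(benzyloxy)methyl]-6-formyl-4,5-dihydroxy-2-methoxybenzoate
Product: 11 methyl 4-(allyloxy)-3-[(benzyloxy)methyl]-6-formyl-5-hydroxy-2-methoxybenzoate
Conditions: NaH (2.2 equiv), DMSO, rt; allyl bromide (1.0 equiv)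
Reagents that add atoms: allyl bromide, C=CCBr
Why: In the dianion the phenoxide ortho to the formyl group is chelated and delocalised into the aldehyde, so Williamson alkylation should occur at the other oxygen, as is known for 2,3-dihydroxybenzaldehydes.

Step 8
Reactants: 11 methyl 4-(allyloxy)-3-[(benzyloxy)methyl]-6-formyl-5-hydroxy-2-methoxybenzoate
Product: 12 methyl 4-(allyloxy)-3-[(benzyloxy)methyl]-6-(1,3-dioxolan-2-yl)-5-hydroxy-2-methoxybenzoate
Conditions: TMSOCH2CH2OTMS, TMSOTf (cat.), CH2Cl2, −78 → −20 °C; pyridine, aq NaHCO3
Reagents that add atoms: 1,2-bis(trimethylsilyloxy)ethane, C[Si](C)(C)OCCO[Si](C)(C)C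
Why: Noyori acetalisation masks the aldehyde under kinetic conditions in which the hindered neighbouring ester does not lactonise, and a cyclic acetal is chosen because it stays intact next to a free phenoxide and later keeps the aldehyde away from rhodium.

Step 9
Reactants: 13 2,2-diethoxyacetaldehyde
Product: 14 1,1-dibromo-3,3-diethoxyprop-1-ene
Conditions: CBr4, PPh3, Et3N, CH2Cl2, 0 °C
Reagents that add atoms: carbon tetrabromide, BrC(Br)(Br)Br
Why: Ramirez dibromo-olefination (first stage of the Corey–Fuchs sequence) converts the aldehyde into the gem-dibromoalkene, and the amine buffer protects the acetal.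

Step 10
Reactants: 12 methyl 4-(allyloxy)-3-[(benzyloxy)methyl]-6-(1,3-dioxolan-2-yl)-5-hydroxy-2-methoxybenzoate; 14 1,1-dibromo-3,3-diethoxyprop-1-ene
Product: 16 methyl 4-(allyloxy)-3-[(benzyloxy)methyl]-5-[(3,3-diethoxyprop-1-yn-1-yl)oxy]-6-(1,3-dioxolan-2-yl)-2-methoxybenzoate, via bromo enol ether 15 (not isolated)
Conditions: CuI (10 mol%), 2,2'-bipyridine (20 mol%), K3PO4, toluene, 110 °C; then KOtBu, 1,4-dioxane, rt
Reagents that add atoms: none
Why: Copper-catalysed Ullmann-type C–O coupling of the phenol with the gem-dibromoalkene should replace the bromide trans to the acetal carbon, and anti dehydrobromination of the bromo enol ether with KOtBu then gives the aryl alkynyl ether, a known two-stage route to ynol ethers from phenols.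

Step 11
Reactants: 16 methyl 4-(allyloxy)-3-[(benzyloxy)methyl]-5-[(3,3-diethoxyprop-1-yn-1-yl)oxy]-6-(1,3-dioxolan-2-yl)-2-methoxybenzoate
Product: 17 methyl 3-[(benzyloxy)methyl]-5-[(3,3-diethoxyprop-1-yn-1-yl)oxy]-6-(1,3-dioxolan-2-yl)-4-hydroxy-2-methoxybenzoate
Conditions: Pd(PPh3)4 (5 mol%), morpholine, THF, rt; filtration through basic alumina, used at once
Reagents that add atoms: none
Why: Tsuji–Trost deallylation with zerovalent palladium and an amine scavenger frees the phenol in a non-acidic medium, so the acid-sensitive ynol ether is not hydrated and the new phenol does not add to it.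

Step 12
Reactants: 17 methyl 3-[(benzyloxy)methyl]-5-[(3,3-diethoxyprop-1-yn-1-yl)oxy]-6-(1,3-dioxolan-2-yl)-4-hydroxy-2-methoxybenzoate; 18 but-2-ynoic acid
Product: 20 methyl 3-[(benzyloxy)methyl]-4-(but-2-ynoyloxy)-5-[(3,3-diethoxyprop-1-yn-1-yl)oxy]-6-(1,3-dioxolan-2-yl)-2-methoxybenzoate, via but-2-ynoyl chloride 19 (not isolated)
Conditions: 18, (COCl)2, DMF (cat.), CH2Cl2, 0 °C → rt, evaporate; 17, NaH, THF, 0 °C; then the acid chloride, −78 → 0 °C
Reagents that add atoms: none
Why: O-acylation of the preformed sodium phenoxide with the acid chloride should give the aryl ynoate without free carboxylic acid (which would add to the ynol ether) and without amine base (which would isomerise the ynoate to an allenoate).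

Step 13
Reactants: 20 methyl 3-[(benzyloxy)methyl]-4-(but-2-ynoyloxy)-5-[(3,3-diethoxyprop-1-yn-1-yl)oxy]-6-(1,3-dioxolan-2-yl)-2-methoxybenzoate; 21 ethoxyacetylene
Product: 22 methyl 9-[(benzyloxy)methyl]-4-(diethoxymethyl)-6-(1,3-dioxolan-2-yl)-3-ethoxy-8-methoxy-1-methyl-11-oxo-11H-dibenzo[b,e][1,4]dioxepine-7-carboxylate
Conditions: [Rh(cod)2]BF4 (10 mol%), rac-BINAP (10 mol%), H2 then Ar, CH2Cl2, rt; 21 (5 equiv); slow addition of 20 at high dilution
Reagents that add atoms: none
Why: Proposed new method: cationic monovalent rhodium is expected to bind the ynoate and the ynol ether, which the two neighbouring catechol oxygens of ring B hold side by side, and to couple them oxidatively to a rhodacyclopentadiene in which the bond between the oxygen-bearing and the acyl-bearing alkyne carbons has formed; ethoxyacetylene then inserts and reductive elimination releases the arene and the catalyst. The closest known reaction type is the [Rh(cod)2]BF4/BINAP-catalysed (2+2+2) cycloaddition of ether- or ester-tethered diynes with monoalkynes, which is established for five- and six-membered tether rings and for alkynyl ethers as partners, but not for a seven-membered ester–ether tether combined with an alkoxyacetylene. Ring C (seven-membered) closes as the tether ring during the oxidative coupling through one new C–C bond, and ring A closes by the cyclotrimerisation itself through the two further C–C bonds to the ethoxyacetylene carbons. No stereocentre is formed. The step needs head-to-tail insertion of ethoxyacetylene, its oxygen-bearing carbon joining the acetal-bearing carbon; the alternating polarity of the six alkyne carbons favours this, since each new bond then joins a donor-polarised to an acceptor-polarised carbon, although the bulk of the acetal works against it, while slow addition of 20 to excess 21 holds back oligomerisation and the masked aldehydes exclude hydroacylation.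

Step 14
Reactants: 22 methyl 9-[(benzyloxy)methyl]-4-(diethoxymethyl)-6-(1,3-dioxolan-2-yl)-3-ethoxy-8-methoxy-1-methyl-11-oxo-11H-dibenzo[b,e][1,4]dioxepine-7-carboxylate
Product: 23 methyl 4-(diethoxymethyl)-6-(1,3-dioxolan-2-yl)-3-ethoxy-9-(hydroxymethyl)-8-methoxy-1-methyl-11-oxo-11H-dibenzo[b,e][1,4]dioxepine-7-carboxylate
Conditions: H2 (1 atm), Pd/C (10%), EtOAc, rt
Reagents that add atoms: none
Why: Hydrogenolysis of the benzyl ether under neutral conditions frees the primary alcohol, with the acetals, aryl ethers and depsidone lactone inert and no alkene or alkyne left in the molecule.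

Step 15
Reactants: 23 methyl 4-(diethoxymethyl)-6-(1,3-dioxolan-2-yl)-3-ethoxy-9-(hydroxymethyl)-8-methoxy-1-methyl-11-oxo-11H-dibenzo[b,e][1,4]dioxepine-7-carboxylate; 24 mono-tert-butyl fumarate ((2E)-4-tert-butoxy-4-oxobut-2-enoic acid)
Product: 25 tert-butyl {[4-(diethoxymethyl)-6-(1,3-dioxolan-2-yl)-3-ethoxy-8-methoxy-7-(methoxycarbonyl)-1-methyl-11-oxo-11H-dibenzo[b,e][1,4]dioxepin-9-yl]methyl} (2E)-but-2-enedioate
Conditions: DCC, DMAP (cat.), CH2Cl2, 0 °C → rt
Reagents that add atoms: none
Why: Steglich esterification acylates the only free hydroxyl group while all phenols and both aldehydes are still masked, and the tert-butyl ester keeps the second fumarate carboxyl from reacting.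

Step 16
Reactants: 25 tert-butyl {[4-(diethoxymethyl)-6-(1,3-dioxolan-2-yl)-3-ethoxy-8-methoxy-7-(methoxycarbonyl)-1-methyl-11-oxo-11H-dibenzo[b,e][1,4]dioxepin-9-yl]methyl} (2E)-but-2-enedioate
Product: 27 the target constitution as the equilibrating pair of lactol epimers, via open formyl acid 26 (not isolated)
Conditions: BCl3 (excess), CH2Cl2, −78 °C → rt; then H2O–THF, 0 °C
Reagents that add atoms: water, O
Why: BCl3 dealkylation should open both acetals, remove the ethyl and methyl groups from the two ether oxygens that sit ortho to a carbonyl group through boron chelates, and cleave the tert-butyl ester and the methyl ester (the latter helped by the neighbouring formyl group), so that hydrolysis gives the formyl acid, which closes to the five-membered lactol by the ring-chain tautomerism of 2-formylbenzoic acids.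

Step 17
Reactants: 27 the target constitution as the equilibrating pair of lactol epimers
Product: 28 the (R)-lactol acetate of the target
Conditions: Burkholderia cepacia lipase (immobilised), vinyl acetate, THF, 40 °C
Reagents that add atoms: vinyl acetate, CC(=O)OC=C
Why: Lipase-catalysed dynamic kinetic resolution (irreversible transesterification with an enol ester) should acetylate only the lactol hydroxyl; by the empirical rule for cyclic secondary carbinols (aryl ring as large, lactone oxygen as medium substituent) the (R) epimer reacts faster, while the lactol keeps racemising through the open formyl acid so all material is funnelled into the configurationally stable (R) acylal.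

Step 18
Reactants: 28 the (R)-lactol acetate of the target
Product: 29 the target, (R) at the hemiacetal carbon
Conditions: Burkholderia cepacia lipase (immobilised), n-BuOH, t-BuOMe–THF, 0–5 °C; cold filtration and cold evaporation, stored as a solid
Reagents that add atoms: none
Why: Lipase-catalysed alcoholysis transfers the acetyl group to butanol through an acyl-enzyme, breaking only the acyl C–O bond so the hemiacetal carbon keeps its (R) configuration, and the same enantiopreference leaves any (S)-acetate behind, while the hindered conjugated fumarate ester is a poor lipase substrate.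

**Compound list**
1 | 4-methoxycatechol | COc1ccc(O)c(O)c1 | starting material
2 | 4-methoxy-1,2-bis(methoxymethoxy)benzene | COCOc1ccc(OC)cc1OCOC | intermediate
3 | [6-methoxy-2,3-bis(methoxymethoxy)phenyl]lithium | COCOc1ccc(OC)c([Li])c1OCOC | intermediate (not isolated)
4 | 2-[(benzyloxy)methyl]-1-methoxy-3,4-bis(methoxymethoxy)benzene | COCOc1ccc(OC)c(COCc2ccccc2)c1OCOC | intermediate
5 | 3-[(benzyloxy)methyl]-1-bromo-2-methoxy-4,5-bis(methoxymethoxy)benzene | COCOc1cc(Br)c(OC)c(COCc2ccccc2)c1OCOC | intermediate
6 | {3-[(benzyloxy)methyl]-2-methoxy-4,5-bis(methoxymethoxy)phenyl}lithium | COCOc1cc([Li])c(OC)c(COCc2ccccc2)c1OCOC | intermediate (not isolated)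
7 | methyl 3-[(benzyloxy)methyl]-2-methoxy-4,5-bis(methoxymethoxy)benzoate | COCOc1cc(C(=O)OC)c(OC)c(COCc2ccccc2)c1OCOC | intermediate
8 | chloro{4-[(benzyloxy)methyl]-3-methoxy-2-(methoxycarbonyl)-5,6-bis(methoxymethoxy)phenyl}magnesium | COCOc1c([Mg]Cl)c(C(=O)OC)c(OC)c(COCc2ccccc2)c1OCOC | intermediate (not isolated)
9 | methyl 3-[(benzyloxy)methyl]-6-formyl-2-methoxy-4,5-bis(methoxymethoxy)benzoate | COCOc1c(C=O)c(C(=O)OC)c(OC)c(COCc2ccccc2)c1OCOC | intermediate
10 | methyl 3-[(benzyloxy)methyl]-6-formyl-4,5-dihydroxy-2-methoxybenzoate | Oc1c(C=O)c(C(=O)OC)c(OC)c(COCc2ccccc2)c1O | intermediate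
11 | methyl 4-(allyloxy)-3-[(benzyloxy)methyl]-6-formyl-5-hydroxy-2-methoxybenzoate | C=CCOc1c(O)c(C=O)c(C(=O)OC)c(OC)c1COCc1ccccc1 | intermediate
12 | methyl 4-(allyloxy)-3-[(benzyloxy)methyl]-6-(1,3-dioxolan-2-yl)-5-hydroxy-2-methoxybenzoate | C=CCOc1c(O)c(C2OCCO2)c(C(=O)OC)c(OC)c1COCc1ccccc1 | intermediate
13 | 2,2-diethoxyacetaldehyde | CCOC(OCC)C=O | starting material
14 | 1,1-dibromo-3,3-diethoxyprop-1-ene | CCOC(OCC)C=C(Br)Br | intermediate
15 | methyl 4-(allyloxy)-3-[(benzyloxy)methyl]-5-{[(Z)-1-bromo-3,3-diethoxyprop-1-en-1-yl]oxy}-6-(1,3-dioxolan-2-yl)-2-methoxybenzoate (aryloxy trans to the acetal carbon, as expected) | C=CCOc1c(O/C(Br)=C/C(OCC)OCC)c(C2OCCO2)c(C(=O)OC)c(OC)c1COCc1ccccc1 | intermediate (not isolated)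
16 | methyl 4-(allyloxy)-3-[(benzyloxy)methyl]-5-[(3,3-diethoxyprop-1-yn-1-yl)oxy]-6-(1,3-dioxolan-2-yl)-2-methoxybenzoate | C=CCOc1c(OC#CC(OCC)OCC)c(C2OCCO2)c(C(=O)OC)c(OC)c1COCc1ccccc1 | intermediate
17 | methyl 3-[(benzyloxy)methyl]-5-[(3,3-diethoxyprop-1-yn-1-yl)oxy]-6-(1,3-dioxolan-2-yl)-4-hydroxy-2-methoxybenzoate | Oc1c(OC#CC(OCC)OCC)c(C2OCCO2)c(C(=O)OC)c(OC)c1COCc1ccccc1 | intermediate
18 | but-2-ynoic acid | CC#CC(=O)O | starting material
19 | but-2-ynoyl chloride | CC#CC(=O)Cl | intermediate (not isolated)
20 | methyl 3-[(benzyloxy)methyl]-4-(but-2-ynoyloxy)-5-[(3,3-diethoxyprop-1-yn-1-yl)oxy]-6-(1,3-dioxolan-2-yl)-2-methoxybenzoate (key-step diyne) | CC#CC(=O)Oc1c(OC#CC(OCC)OCC)c(C2OCCO2)c(C(=O)OC)c(OC)c1COCc1ccccc1 | intermediate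
21 | ethoxyacetylene | C#COCC | starting material
22 | methyl 9-[(benzyloxy)methyl]-4-(diethoxymethyl)-6-(1,3-dioxolan-2-yl)-3-ethoxy-8-methoxy-1-methyl-11-oxo-11H-dibenzo[b,e][1,4]dioxepine-7-carboxylate (protected depsidone) | Cc1cc(OCC)c(C(OCC)OCC)c2c1C(=O)Oc1c(COCc3ccccc3)c(OC)c(C(=O)OC)c(C3OCCO3)c1O2 | intermediate
23 | methyl 4-(diethoxymethyl)-6-(1,3-dioxolan-2-yl)-3-ethoxy-9-(hydroxymethyl)-8-methoxy-1-methyl-11-oxo-11H-dibenzo[b,e][1,4]dioxepine-7-carboxylate | Cc1cc(OCC)c(C(OCC)OCC)c2c1C(=O)Oc1c(CO)c(OC)c(C(=O)OC)c(C3OCCO3)c1O2 | intermediate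
24 | mono-tert-butyl fumarate | CC(C)(C)OC(=O)/C=C/C(=O)O | starting material
25 | tert-butyl {[4-(diethoxymethyl)-6-(1,3-dioxolan-2-yl)-3-ethoxy-8-methoxy-7-(methoxycarbonyl)-1-methyl-11-oxo-11H-dibenzo[b,e][1,4]dioxepin-9-yl]methyl} (2E)-but-2-enedioate | Cc1cc(OCC)c(C(OCC)OCC)c2c1C(=O)Oc1c(COC(=O)/C=C/C(=O)OC(C)(C)C)c(OC)c(C(=O)OC)c(C3OCCO3)c1O2 | intermediate
26 | 9-({[(2E)-3-carboxyprop-2-enoyl]oxy}methyl)-4,6-diformyl-3,8-dihydroxy-1-methyl-11-oxo-11H-dibenzo[b,e][1,4]dioxepine-7-carboxylic acid (open formyl acid) | Cc1cc(O)c(C=O)c2c1C(=O)Oc1c(COC(=O)/C=C/C(=O)O)c(O)c(C(=O)O)c(C=O)c1O2 | intermediate (not isolated)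
27 | target constitution with the fused 3-hydroxyphthalide closed, both configurations at the hemiacetal carbon in equilibrium | Cc1cc(O)c(C=O)c2c1C(=O)Oc1c(COC(=O)/C=C/C(=O)O)c(O)c3c(c1O2)C(O)OC3=O | intermediate
28 | (R)-lactol acetate of the target (acetoxy in place of the hemiacetal hydroxyl) | Cc1cc(O)c(C=O)c2c1C(=O)Oc1c(COC(=O)/C=C/C(=O)O)c(O)c3c(c1O2)[C@H](OC(C)=O)OC3=O | intermediate
29 | target: depsidone with ring A carrying methyl, hydroxy and formyl, ring B carrying the (E)-3-carboxyacryloyloxymethyl group, hydroxy and the fused (R)-3-hydroxyphthalide | Cc1cc(O)c(C=O)c2c1C(=O)Oc1c(COC(=O)/C=C/C(=O)O)c(O)c3c(c1O2)[C@H](O)OC3=O | target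

**Step count**
Total: 18 steps. Longest linear sequence: 17 steps (steps 1–8 and 10–18, from 1 to 29); step 9 is a one-step side branch.

**Steps most likely to fail**

1. Step 13. The aryl ester has to turn into its less favoured conformation to bring the ynoate next to the ynol ether, and the tether ring is seven-membered, so oxidative coupling of the two tethered alkynes may be slow. Ethoxyacetylene may then trimerise on its own or insert with the opposite orientation.
Fallback by known chemistry (nucleophilic aromatic substitution, then lactonisation), setting out from 12 and returning at 22. Ring A is made separately from 3-fluoro-5-methylphenol. O-Ethylation gives 1-ethoxy-3-fluoro-5-methylbenzene F1. Lithiation between fluorine and ethoxy and formylation with DMF give 2-ethoxy-6-fluoro-4-methylbenzaldehyde F2. With the aldehyde masked in the flask as its lithium amino alkoxide, a second lithiation at the only remaining position ortho to fluorine and carboxylation give 4-ethoxy-2-fluoro-3-formyl-6-methylbenzoic acid F3, which is converted into allyl 4-ethoxy-2-fluoro-3-formyl-6-methylbenzoate F4. The phenoxide of 12 (K2CO3, DMF) displaces the fluoride, which is activated by the ortho formyl and ortho ester groups, to give the diaryl ether aldehyde F5. Triethyl orthoformate with a trace of acid turns the aldehyde into the diethyl acetal F6. Zerovalent palladium with morpholine removes the allyl ether and the allyl ester together to give the hydroxy acid F7. Yamaguchi or carbodiimide lactonisation between the ring A carboxyl and the ring B phenol then closes ring C to 22.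

2. Step 10. Copper-mediated C–O bond formation at a phenol flanked by two ortho substituents may be slow, with double substitution to a ketene acetal or decomposition on long heating competing.
Fallback from 12, returning at 16. Bromination of 1,1-diethoxypropan-2-one gives 1-bromo-3,3-diethoxypropan-2-one F8, with which 12 is O-alkylated (K2CO3, acetone; Williamson etherification, reliable for hindered phenols) to the aryloxy ketone F9. Kinetic enolisation toward the aryloxy-bearing methylene with KHMDS and trapping with PhNTf2 give the enol triflate F10 (geometry not controlled), and KOtBu in THF at −78 °C eliminates triflate to give the ynol ether 16.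

3. Step 17. The lipase may accept the bulky tetracyclic lactol poorly or with low enantioselectivity, ring-chain equilibration may be too slow for a dynamic resolution, and the configuration may erode in the deacetylation that follows.
Fallback from 27, returning at 29, by crystallisation-induced diastereomer transformation in place of both enzymatic steps. 27 is combined with one equivalent of an enantiopure tertiary amine, here N,N-dimethyl-1-phenylethylamine (whichever enantiomer gives the (R)-lactol salt as the less soluble one). In a solvent where the lactol epimerises through the open formyl acid, the less soluble diastereomer, the N,N-dimethyl-1-phenylethylammonium salt of 29 F11, should crystallise and draw the equilibrium to one configuration. The filtered salt is partitioned cold between dilute aqueous acid and EtOAc to release 29.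

**Further compounds**
F1 | step 13 | 1-ethoxy-3-fluoro-5-methylbenzene | CCOc1cc(C)cc(F)c1
F2 | step 13 | 2-ethoxy-6-fluoro-4-methylbenzaldehyde | CCOc1cc(C)cc(F)c1C=O
F3 | step 13 | 4-ethoxy-2-fluoro-3-formyl-6-methylbenzoic acid | CCOc1cc(C)c(C(=O)O)c(F)c1C=O
F4 | step 13 | allyl 4-ethoxy-2-fluoro-3-formyl-6-methylbenzoate | CCOc1cc(C)c(C(=O)OCC=C)c(F)c1C=O
F5 | step 13 | diaryl ether aldehyde from 12 and F4 (ring A allyl ester, free formyl group) | CCOc1cc(C)c(C(=O)OCC=C)c(Oc2c(OCC=C)c(COCc3ccccc3)c(OC)c(C(=O)OC)c2C2OCCO2)c1C=O
F6 | step 13 | diethyl acetal of F5 | CCOc1cc(C)c(C(=O)OCC=C)c(Oc2c(OCC=C)c(COCc3ccccc3)c(OC)c(C(=O)OC)c2C2OCCO2)c1C(OCC)OCC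
F7 | step 13 | hydroxy acid (seco acid of 22) | CCOc1cc(C)c(C(=O)O)c(Oc2c(O)c(COCc3ccccc3)c(OC)c(C(=O)OC)c2C2OCCO2)c1C(OCC)OCC
F8 | step 10 | 1-bromo-3,3-diethoxypropan-2-one | CCOC(OCC)C(=O)CBr
F9 | step 10 | methyl 4-(allyloxy)-3-[(benzyloxy)methyl]-5-(3,3-diethoxy-2-oxopropoxy)-6-(1,3-dioxolan-2-yl)-2-methoxybenzoate | CCOC(OCC)C(=O)COc1c(OCC=C)c(COCc2ccccc2)c(OC)c(C(=O)OC)c1C1OCCO1
F10 | step 10 | enol triflate of F9 (aryloxy-substituted alkene, geometry not controlled) | CCOC(OCC)C(OS(=O)(=O)C(F)(F)F)=COc1c(OCC=C)c(COCc2ccccc2)c(OC)c(C(=O)OC)c1C1OCCO1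
F11 | step 17 | N,N-dimethyl-1-phenylethylammonium salt of 29 (enantiopure cation drawn without its configuration) | CC([NH+](C)C)c1ccccc1.Cc1cc(O)c(C=O)c2c1C(=O)Oc1c(COC(=O)/C=C/C(=O)[O-])c(O)c3c(c1O2)[C@H](O)OC3=O
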